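The ring is numbered O1, C2 (ring A), C3 and C4 (methyl groups), C5 (ring B), and the plan cuts C3–C4, O1–C2 and O1–C5. It exploits two features: C3–C4 joins the side-chain termini of two arylpropenes, and C2 and C5 lie para to aryl oxygens. The ring is therefore two (E)-propenylphenols plus water. Its twofold-symmetric all-trans core asks a chiral host only to pair like faces. One oxidation makes all three bonds, the ring and four stereocentres. Each precursor phenol has both ortho carbons blocked: ring B by its methoxy groups, ring A by methoxy and a sacrificial bromine. The bromine is removed before the final double O-methylation.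

Key step: step 4

Stereochemical remark: the target is the all-trans (2S,3S,4S,5S) isomer, with aryl at C2 and methyl at C4 on one face and methyl at C3 and aryl at C5 on the other. Only C2 and C5 can be corrected by equilibration. The trans relation of C3/C4 and the absolute sense are fixed for good when C3–C4 forms.

Assumption: a dirigent-type protein that accepts 3,5-disubstituted propenylphenoxyl radicals and pairs their Re faces can be found. The search would screen homologues from plants that make 8–8' propenylphenol lignans, or evolve a (+)-pinoresinol-forming protein, since known wild types are tuned to coniferyl alcohol.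

Step 1
Reactants: 1 eugenol (4-allyl-2-methoxyphenol)
Product: 2 4-allyl-2-bromo-6-methoxyphenol
Conditions: NBS (1.0 equiv), iPr2NH (10 mol%), CH2Cl2, 0 °C
Reagents that add atoms: N-bromosuccinimide, O=C1CCC(=O)N1Br
Why: Amine-catalysed electrophilic aromatic bromination is steered by the free hydroxyl group to its only open ortho carbon (the para carbon carries the allyl group) and should outrun attack on the unactivated terminal alkene.

Step 2
Reactants: 2 4-allyl-2-bromo-6-methoxyphenol
Product: 3 (E)-2-bromo-6-methoxy-4-(prop-1-en-1-yl)phenol
Conditions: RuHCl(CO)(PPh3)3 (1 mol%), toluene, 80 °C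
Reagents that add atoms: none
Why: Ruthenium hydride catalysed alkene isomerisation (hydrometalation/β-hydride elimination) moves the double bond into conjugation with the arene and should settle on the thermodynamically preferred E-alkene, while phenol and aryl bromide stay inert.

Step 3
Reactants: 4 4-allyl-2,6-dimethoxyphenol
Product: 5 (E)-2,6-dimethoxy-4-(prop-1-en-1-yl)phenol
Conditions: RuHCl(CO)(PPh3)3 (1 mol%), toluene, 80 °C
Reagents that add atoms: none
Why: The same ruthenium hydride catalysed allyl-to-propenyl isomerisation applies, with conjugation as driving force and the E-geometry set thermodynamically.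

Step 4
Reactants: 3 (E)-2-bromo-6-methoxy-4-(prop-1-en-1-yl)phenol; 5 (E)-2,6-dimethoxy-4-(prop-1-en-1-yl)phenol
Product: 9 (2S,3S,4S,5S)-2-(3-bromo-4-hydroxy-5-methoxyphenyl)-5-(4-hydroxy-3,5-dimethoxyphenyl)-3,4-dimethyltetrahydrofuran, via bis(quinone methide) 6 (not isolated), via hydroxy quinone methide 7 (not isolated), via C2/C5-epimeric tetrahydrofurans 8 (not isolated)
Conditions: laccase (Trametes versicolor), air, dirigent protein variant (Re,Re-pairing), NaOAc buffer pH 5/acetone 4:1, 25 °C, 3 (3 equiv), 5 added over 6 h; EtOAc extraction, then CSA (10 mol%), CH2Cl2, 23 °C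
Reagents that add atoms: water, O
Why: Proposed new method: laccase/O2 takes one electron and one proton from each phenol, the two phenoxyl radicals (spin at the side-chain terminus) combine tail to tail to make C3–C4 in 6, water adds to the more electrophilic bromo-substituted quinone methide carbon (C2) with rearomatisation of ring A to give 7, and the new hydroxyl group adds to the second quinone methide carbon (C5). The closest known reaction types are the laccase-, peroxidase- or FeCl3-mediated racemic 8–8' dimerisation of propenylphenols with water capture and the dirigent-protein-guided coupling of coniferyl alcohol radicals to (+)-pinoresinol, whereas an enantioselective hetero-coupling of propenylphenols has not been shown. The one ring closes by 5-exo-trig oxa-conjugate addition (O1–C5), the attacked C=C lying outside the new ring. C3 and C4 are set irreversibly in the radical combination by the host, which must offer the Re face of the terminal carbon of both radicals (the spatial equivalent of the si–si pairing that leads to (+)-pinoresinol), thereby fixing the trans-dimethyl relation and the absolute sense, and because the core is twofold-symmetric it does not matter which radical fills which pocket. C2 and C5 are set thermodynamically, since acid reopens the p-hydroxybenzyl ether bonds of 8 through the quinone methide and lets each aryl group settle trans to its neighbouring methyl group. Coupling at 8–8' instead of 8–5' is secured by substituents on all four ortho carbons (Br and OMe on ring A, two OMe on ring B), and hetero- over homo-coupling by slow addition of the more easily oxidised 5 to excess 3, so that the longer-lived syringyl radical meets mainly radicals of 3.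

Step 5
Reactants: 9 (2S,3S,4S,5S)-2-(3-bromo-4-hydroxy-5-methoxyphenyl)-5-(4-hydroxy-3,5-dimethoxyphenyl)-3,4-dimethyltetrahydrofuran
Product: 10 (2S,3S,4S,5S)-2-(4-hydroxy-3-methoxyphenyl)-5-(4-hydroxy-3,5-dimethoxyphenyl)-3,4-dimethyltetrahydrofuran
Conditions: H2 (1 atm), 10% Pd/C, Et3N (3 equiv), MeOH, 23 °C
Reagents that add atoms: none
Why: Catalytic hydrodehalogenation of the aryl bromide is fast at one atmosphere, and the amine that takes up HBr also slows hydrogenolysis of the benzylic C–O bonds, so the four stereocentres should stay untouched.

Step 6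
Reactants: 10 (2S,3S,4S,5S)-2-(4-hydroxy-3-methoxyphenyl)-5-(4-hydroxy-3,5-dimethoxyphenyl)-3,4-dimethyltetrahydrofuran; 11 iodomethane
Product: 12 5-methoxygalbelgin, (2S,3S,4S,5S)-2-(3,4-dimethoxyphenyl)-5-(3,4,5-trimethoxyphenyl)-3,4-dimethyltetrahydrofuran
Conditions: MeI (4 equiv), K2CO3, DMF, 23 °C
Reagents that add atoms: iodomethane, CI
Why: Williamson ether synthesis (SN2 of both phenoxides on MeI) touches no stereocentre, and capping the phenols shuts the quinone methide pathway by which the ring could reopen.

Compound list
1 | eugenol (4-allyl-2-methoxyphenol) | COc1cc(CC=C)ccc1O | starting material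
2 | 4-allyl-2-bromo-6-methoxyphenol | COc1cc(CC=C)cc(Br)c1O | intermediate
3 | (E)-2-bromo-6-methoxy-4-(prop-1-en-1-yl)phenol (isoeugenol with bromine ortho to OH) | COc1cc(/C=C/C)cc(Br)c1O | intermediate
4 | 4-allyl-2,6-dimethoxyphenol | COc1cc(CC=C)cc(OC)c1O | starting material
5 | (E)-2,6-dimethoxy-4-(prop-1-en-1-yl)phenol | COc1cc(/C=C/C)cc(OC)c1O | intermediate
6 | 4-[(2S,3S)-4-(3-bromo-5-methoxy-4-oxocyclohexa-2,5-dien-1-ylidene)-2,3-dimethylbutylidene]-2,6-dimethoxycyclohexa-2,5-dien-1-one (exocyclic alkene geometry at ring A undefined) | COC1=CC(=C[C@@H](C)[C@H](C)C=C2C=C(OC)C(=O)C(OC)=C2)C=C(Br)C1=O | intermediate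
7 | hydrate of 6 at C2: ring A rearomatised to the phenol, benzylic OH at C2 (both epimers), C3 and C4 spatially as in 6, ring B still a quinone methide (water attack at C5 first would converge on the same ring) | COc1cc(C(O)[C@@H](C)[C@H](C)C=C2C=C(OC)C(=O)C(OC)=C2)cc(Br)c1O | intermediate
8 | (3S,4S)-2-(3-bromo-4-hydroxy-5-methoxyphenyl)-5-(4-hydroxy-3,5-dimethoxyphenyl)-3,4-dimethyltetrahydrofuran, kinetic mixture of epimers at C2 and C5 | COc1cc(C2OC(c3cc(OC)c(O)c(OC)c3)[C@@H](C)[C@@H]2C)cc(Br)c1O | intermediate
9 | (2S,3S,4S,5S)-2-(3-bromo-4-hydroxy-5-methoxyphenyl)-5-(4-hydroxy-3,5-dimethoxyphenyl)-3,4-dimethyltetrahydrofuran (all-trans) | COc1cc([C@H]2O[C@H](c3cc(OC)c(O)c(OC)c3)[C@@H](C)[C@@H]2C)cc(Br)c1O | intermediate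
10 | (2S,3S,4S,5S)-2-(4-hydroxy-3-methoxyphenyl)-5-(4-hydroxy-3,5-dimethoxyphenyl)-3,4-dimethyltetrahydrofuran (all-trans) | COc1cc([C@H]2O[C@H](c3cc(OC)c(O)c(OC)c3)[C@@H](C)[C@@H]2C)ccc1O | intermediate
11 | iodomethane | CI | starting material
12 | 5-methoxygalbelgin, (2S,3S,4S,5S)-2-(3,4-dimethoxyphenyl)-5-(3,4,5-trimethoxyphenyl)-3,4-dimethyltetrahydrofuran | COc1ccc([C@H]2O[C@H](c3cc(OC)c(OC)c(OC)c3)[C@@H](C)[C@@H]2C)cc1OC | target

Total step count: 6. Longest linear sequence: 5 (steps 1, 2, 4, 5, 6).

Steps most likely to fail

1. Step 4 (Proposed new method).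
- Radical pairing outside the host would erode enantiomeric purity.
- Unlike-face pairing would divert material into the cis-dimethyl series, which no equilibration can repair.
- Other threats are statistical homo-coupling, carbon–oxygen (8–O–4') coupling and further oxidation of the product phenols by the enzyme.
- Friedel–Crafts closure onto the electron-rich ring B could occur during the acid treatment.

Fallback (known chemistry, absolute control by classical resolution): setting out from 3 and 5, the same cascade is run without any host (horseradish peroxidase, H2O2, aqueous acetone, then CSA in CH2Cl2). This should give 9 as a racemate together with its mirror image, (2R,3R,4R,5R)-2-(3-bromo-4-hydroxy-5-methoxyphenyl)-5-(4-hydroxy-3,5-dimethoxyphenyl)-3,4-dimethyltetrahydrofuran F1. The hetero-dimer should be separable from both homo-dimers through its single bromine atom. Acylation of both phenols with (1S)-(−)-camphanic chloride (Et3N, DMAP, CH2Cl2) should give two diastereomers, the bis(camphanate) of 9 F2 and the bis(camphanate) of the mirror image F3. These are parted by crystallisation or chromatography, and the bromine atom allows assignment by anomalous X-ray dispersion. LiOH in THF/H2O cleaves F2, and the route is rejoined at 9.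

2. Step 5. Hydrogenolysis of the doubly activated benzylic C–O bonds may compete with C–Br cleavage, or the catalyst may be poisoned before debromination is complete.

Fallback (halogen–metal exchange in place of catalytic reduction): setting out from 9, both phenols are methylated first (MeI, K2CO3, DMF) to (2S,3S,4S,5S)-2-(3-bromo-4,5-dimethoxyphenyl)-5-(3,4,5-trimethoxyphenyl)-3,4-dimethyltetrahydrofuran F4. Treatment with n-BuLi in THF at −78 °C should give the corresponding aryllithium F5. Protonation with MeOH rejoins the route at 12, bypassing 10.

3. Step 1. Bromine transfer to the allyl double bond, or substitution para to the methoxy group, may compete with the ortho-hydroxyl substitution.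

Fallback (alkene masked as its dibromide): setting out from 1, Br2 (2 equiv, CH2Cl2, 0 °C) deliberately brominates both ring and alkene to 2-bromo-4-(2,3-dibromopropyl)-6-methoxyphenol F6. Zinc dust in AcOH/EtOH then removes the vicinal bromines by reductive elimination, leaves the aryl bromide in place, and rejoins the route at 2.

Further compounds
F1 | step 4 | (2R,3R,4R,5R)-2-(3-bromo-4-hydroxy-5-methoxyphenyl)-5-(4-hydroxy-3,5-dimethoxyphenyl)-3,4-dimethyltetrahydrofuran | COc1cc([C@@H]2O[C@@H](c3cc(OC)c(O)c(OC)c3)[C@H](C)[C@H]2C)cc(Br)c1O
F2 | step 4 | bis[(1S,4R)-camphanate] of 9 | COc1cc([C@H]2O[C@H](c3cc(OC)c(OC(=O)[C@@]45CC[C@@](C)(C(=O)O4)C5(C)C)c(OC)c3)[C@@H](C)[C@@H]2C)cc(Br)c1OC(=O)[C@@]67CC[C@@](C)(C(=O)O6)C7(C)C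
F3 | step 4 | bis[(1S,4R)-camphanate] of F1 | COc1cc([C@@H]2O[C@@H](c3cc(OC)c(OC(=O)[C@@]45CC[C@@](C)(C(=O)O4)C5(C)C)c(OC)c3)[C@H](C)[C@H]2C)cc(Br)c1OC(=O)[C@@]67CC[C@@](C)(C(=O)O6)C7(C)C
F4 | step 5 | (2S,3S,4S,5S)-2-(3-bromo-4,5-dimethoxyphenyl)-5-(3,4,5-trimethoxyphenyl)-3,4-dimethyltetrahydrofuran | COc1cc([C@H]2O[C@H](c3cc(OC)c(OC)c(OC)c3)[C@@H](C)[C@@H]2C)cc(Br)c1OC
F5 | step 5 | aryllithium from F4 (Li in place of Br) | COc1cc([C@H]2O[C@H](c3cc(OC)c(OC)c(OC)c3)[C@@H](C)[C@@H]2C)cc([Li])c1OC
F6 | step 1 | 2-bromo-4-(2,3-dibromopropyl)-6-methoxyphenol (racemic) | COc1cc(CC(Br)CBr)cc(Br)c1O
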